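**Retrosynthetic overview**
1. Target 36 ⇐ bis-silyl ether 35 ⇐ (E)-alkene 32. The strategy rests on the C8 acetoxy methine and the C1′ tertiary carbinol: their two C–O bonds lie syn across the C8–C1′ bond that joins hydrindane C1 to the bromocyclohexane, and both are made in one iodonium-mediated cis-dioxygenation of the exocyclic C8=C1′ alkene (no ring forms).
2. 32 ⇐ hydrindane aldehyde 19 + tetrazolyl sulfone 31 (Julia–Kocienski, C8=C1′).
3. 19: cyclopentane ring last (C1–C2, intramolecular aldol of dialdehyde 17); cyclohexane ring first (C3a–C7a, bromonium-relayed epoxide/silyl enol ether cyclisation of 10); C7 carbinol by methyl addition; absolute configuration from an asymmetric epoxidation.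
4. 31: bromocyclohexane ring (C5′–C6′) by solvolytic cyclisation of bromochloride 24; the bromide stereocentre comes from an enantioselective bromochlorination of prenol.
5. Ring order: hydrindane six-membered ring, then its five-membered ring; bromocyclohexane ring in parallel; union; dioxygenation.

Key step: step 26

Remark: atom labels are those of the target (hydrindane C1–C7a, carbinol carbon C8, cyclohexane C1′–C6′; the C7a–H face is α); 4, 23 and both tartrate esters are taken as purchasable; centres that are lost again (carbinol carbon of 28–31, ester-bearing carbons of 24–26, enol-ether geometry of 15) are carried as mixtures.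

**Hydrindane fragment**

Step 1
Reactants: 1 dimethyl (2-oxopropyl)phosphonate; 2 1-bromo-3-methylbut-2-ene
Product: 3 dimethyl (6-methyl-2-oxohept-5-en-1-yl)phosphonate
Conditions: NaH, THF, 0 °C; n-BuLi; then 2, 0 °C
Reagents that add atoms: none
Why: γ-alkylation of a β-keto phosphonate dianion, in which the more basic terminal carbanion is alkylated (SN2) by the allylic bromide and the phosphonate-stabilised site is kept for step 2.

Step 2
Reactants: 3 dimethyl (6-methyl-2-oxohept-5-en-1-yl)phosphonate; 4 2-[(tert-butyldimethylsilyl)oxy]acetaldehyde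
Product: 5 (2E)-1-[(tert-butyldimethylsilyl)oxy]-8-methylnona-2,7-dien-4-one
Conditions: LiCl, iPr2NEt, MeCN, rt
Reagents that add atoms: none
Why: Horner–Wadsworth–Emmons olefination under mild LiCl/amine conditions, which should give the (E)-enone (future C7=O, C7a=C1, C8–O).

Step 3
Reactants: 5 (2E)-enone
Product: 6 (2E,7E)-1-[(tert-butyldimethylsilyl)oxy]-9-hydroxy-8-methylnona-2,7-dien-4-one
Conditions: SeO2 (cat.), t-BuOOH, salicylic acid (cat.), CH2Cl2, rt
Reagents that add atoms: tert-butyl hydroperoxide, CC(C)(C)OO (oxygen relayed through catalytic SeO2)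
Why: SeO2 allylic oxidation (ene reaction, then [2,3]-sigmatropic shift) takes the (E)-methyl of the trisubstituted alkene and should leave the electron-poor enone untouched.

Step 4
Reactants: 6 allylic alcohol
Product: 7 (2E)-1-[(tert-butyldimethylsilyl)oxy]-6-[(2R,3R)-3-(hydroxymethyl)-3-methyloxiran-2-yl]hex-2-en-4-one
Conditions: Ti(OiPr)4 (cat.), D-(−)-diethyl tartrate, t-BuOOH, 4 Å MS, CH2Cl2, −20 °C
Reagents that add atoms: tert-butyl hydroperoxide, CC(C)(C)OO
Why: Katsuki–Sharpless asymmetric epoxidation, in which the D-(−)-tartrate delivers oxygen to the alkene face that makes both oxirane carbons R (reagent control), fixing C3a and, after inversion in step 5, C4.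

Step 5
Reactants: 7 epoxy alcohol
Product: 8 (2E,7S,8R)-7-bromo-1-[(tert-butyldimethylsilyl)oxy]-8,9-dihydroxy-8-methylnon-2-en-4-one
Conditions: Ti(OiPr)4, Et2NH·HBr, CH2Cl2, 0 °C → rt
Reagents that add atoms: diethylammonium bromide, CC[NH2+]CC.[Br-]
Why: titanium-chelate-directed opening of a 2,3-epoxy alcohol at the carbon remote from the carbinol, where bromide enters at C4 with inversion (C4 S) and the tertiary C3a–O bond is untouched; the conjugated ketone is expected to be too poor a neighbouring group to compete.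

Step 6
Reactants: 8 bromohydrin diol
Product: 9 (2E,7S)-7-bromo-1-[(tert-butyldimethylsilyl)oxy]-7-[(2R)-2-methyloxiran-2-yl]hept-2-en-4-one
Conditions: PPh3, DIAD, PhMe, 0 → 60 °C
Reagents that add atoms: none
Why: Mitsunobu cyclodehydration of a primary/tertiary 1,2-diol, in which the tertiary hydroxyl displaces the primary oxyphosphonium group (3-exo-tet), so C3a keeps its configuration and its oxygen becomes a leaving group inside an oxirane.

Step 7
Reactants: 9 bromo epoxide
Product: 10 (3Z,7S)-7-bromo-1-[(tert-butyldimethylsilyl)oxy]-7-[(2R)-2-methyloxiran-2-yl]-4-[(triethylsilyl)oxy]hept-3-ene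
Conditions: Et3SiH, RhCl(PPh3)3 (cat.), PhH, 50 °C
Reagents that add atoms: triethylsilane, CC[SiH](CC)CC
Why: Rh-catalysed 1,4-hydrosilylation of an enone with a monohydrosilane gives the silyl enol ether regiospecifically at C7/C7a, and addition through the s-cis enone should give the (Z)-isomer needed to place the C7a side chain equatorial in step 8.

Step 8
Reactants: 10 (Z)-silyl enol ether
Product: 11 (2S,3R,4S)-4-bromo-2-{2-[(tert-butyldimethylsilyl)oxy]ethyl}-3-(hydroxymethyl)-3-methylcyclohexan-1-one
Conditions: MeAlCl2, CH2Cl2, −78 → −40 °C; aq. NaHCO3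
Reagents that add atoms: none
Why: Proposed new method: MeAlCl2 should ionise the 2,2-disubstituted oxirane at the tertiary carbon C3a with anchimeric help from the anti C4 bromine, and the bromonium ion should be opened at C3a by C7a of the (Z)-silyl enol ether through a chair (6-endo closure of the six-membered ring via the C3a–C7a bond; Br equatorial, C3a methyl axial, both arms equatorial), giving net retention at C3a and C7a–H trans to the methyl group; the closest known reactions are the Lewis-acid epoxide-initiated cation–olefin cyclisation terminated by a silyl enol ether and the generation of configurationally defined bromonium ions by ionising a tertiary leaving group next to a secondary bromide.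

Step 9
Reactants: 11 hydroxy ketone
Product: 12 (1R,2S,3R,4S)-4-bromo-2-{2-[(tert-butyldimethylsilyl)oxy]ethyl}-3-(hydroxymethyl)-1,3-dimethylcyclohexan-1-ol
Conditions: MeLi, CeCl3, THF, −78 °C
Reagents that add atoms: methyllithium, [Li]C
Why: organocerium addition to a hindered enolisable ketone without epimerising C7a; the axial C3a methyl blocks the axial trajectory, so the methyl group should enter equatorially and the new C7 hydroxyl is axial (C7 R).

Step 10
Reactants: 12 diol
Product: 13 (1R,2S,3R,6S)-6-bromo-2-{2-[(tert-butyldimethylsilyl)oxy]ethyl}-3-hydroxy-1,3-dimethylcyclohexane-1-carbaldehyde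
Conditions: Dess–Martin periodinane, NaHCO3, CH2Cl2, 0 °C → rt
Reagents that add atoms: none
Why: Dess–Martin oxidation of the primary neopentyl alcohol; the tertiary alcohol cannot be oxidised and the aldehyde has no α-hydrogen.

Step 11
Reactants: 13 hydroxy aldehyde
Product: 14 (1R,2S,3R,6S)-6-bromo-3-[(tert-butyldimethylsilyl)oxy]-2-{2-[(tert-butyldimethylsilyl)oxy]ethyl}-1,3-dimethylcyclohexane-1-carbaldehyde
Conditions: TBSOTf, 2,6-lutidine, CH2Cl2, 0 °C → rt
Reagents that add atoms: tert-butyldimethylsilyl trifluoromethanesulfonate, CC(C)(C)[Si](C)(C)OS(=O)(=O)C(F)(F)F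
Why: silyl triflate silylation of the hindered axial C7 alcohol, which would otherwise form lactols with the C8 aldehydes of steps 14–16 and trap the wrong C1 epimer.

Step 12
Reactants: 14 aldehyde
Product: 15 methyl enol ether of the homologated aldehyde (14 with the formyl group replaced by 2-methoxyvinyl; E/Z mixture)
Conditions: Ph3P(CH2OMe)Cl, KHMDS, THF, −78 → 0 °C
Reagents that add atoms: (methoxymethyl)triphenylphosphonium chloride, COC[P+](c1ccccc1)(c1ccccc1)c1ccccc1.[Cl-]
Why: Wittig methoxymethylenation of the hindered non-enolisable aldehyde adds C2 (one-carbon homologation); the C4 bromide is gauche to the C3–C3a bond, so Grob fragmentation of the betaine is not aligned.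

Step 13
Reactants: 15 enol ether
Product: 16 2-[(1S,2S,3R,6S)-6-bromo-3-[(tert-butyldimethylsilyl)oxy]-2-(2-hydroxyethyl)-1,3-dimethylcyclohexyl]acetaldehyde
Conditions: 1 M HCl, THF, rt
Reagents that add atoms: water, O
Why: aqueous acid hydrolyses the enol ether to the C2 aldehyde and cleaves the primary silyl ether, while the hindered tertiary silyl ether should survive.

Step 14
Reactants: 16 hydroxy aldehyde
Product: 17 2-[(1S,2S,3R,6S)-6-bromo-3-[(tert-butyldimethylsilyl)oxy]-1,3-dimethyl-2-(2-oxoethyl)cyclohexyl]acetaldehyde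
Conditions: Dess–Martin periodinane, NaHCO3, CH2Cl2, 0 °C
Reagents that add atoms: none
Why: Dess–Martin oxidation gives the dialdehyde under non-basic conditions that avoid premature aldol reaction.

Step 15
Reactants: 17 dialdehyde
Product: 18 (1S,2R,3aS,4S,7R,7aS)-4-bromo-7-[(tert-butyldimethylsilyl)oxy]-2-hydroxy-3a,7-dimethyloctahydro-1H-indene-1-carbaldehyde
Conditions: L-proline (cat.), DMSO, rt
Reagents that add atoms: none
Why: proline-catalysed intramolecular (5-enolexo) aldol reaction, in which the enamine forms at the less hindered C8 aldehyde and C1 attacks the C2 aldehyde to close the trans-fused five-membered ring; substrate control should place the C2 oxygen trans to the angular methyl and the epimerisable C1 formyl group trans to the C7a–C7 bond.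

Step 16
Reactants: 18 aldol
Product: 19 (1S,2R,3aS,4S,7R,7aS)-4-bromo-2,7-bis[(tert-butyldimethylsilyl)oxy]-3a,7-dimethyloctahydro-1H-indene-1-carbaldehyde
Conditions: TBSOTf, 2,6-lutidine, CH2Cl2, −78 °C
Reagents that add atoms: tert-butyldimethylsilyl trifluoromethanesulfonate, CC(C)(C)[Si](C)(C)OS(=O)(=O)C(F)(F)F
Why: low-temperature silylation of the β-hydroxy aldehyde with a silyl triflate and a hindered base avoids retro-aldol reaction and elimination.

**Bromocyclohexane fragment**

Step 17
Reactants: 20 3-methylbut-2-en-1-ol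
Product: 21 (2S)-2-bromo-3-chloro-3-methylbutan-1-ol
Conditions: NBS, ClTi(OiPr)3, chiral tridentate Schiff-base ligand (cat., the enantiomer giving the S bromide), hexane, −20 °C
Reagents that add atoms: N-bromosuccinimide, O=C1CCC(=O)N1Br; chlorotitanium triisopropoxide, CC(C)O[Ti](Cl)(OC(C)C)OC(C)C
Why: catalytic enantioselective bromochlorination of an allylic alcohol, in which the titanium-bound alkoxide directs Br+ to one alkene face and chloride opens the bromonium ion anti at the tertiary carbon, so the ligand sets the future C4′ bromide.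

Step 18
Reactants: 21 bromochloro alcohol
Product: 22 (2S)-2-bromo-3-chloro-3-methylbutyl trifluoromethanesulfonate
Conditions: Tf2O, 2,6-lutidine, CH2Cl2, −78 °C
Reagents that add atoms: trifluoromethanesulfonic anhydride, O=S(=O)(OS(=O)(=O)C(F)(F)F)C(F)(F)F
Why: O-sulfonylation of the primary alcohol at low temperature gives the triflate, which is used at once.

Step 19
Reactants: 22 triflate; 23 di-tert-butyl 3-oxopentanedioate
Product: 24 di-tert-butyl 2-[(2S)-2-bromo-3-chloro-3-methylbutyl]-3-oxopentanedioate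
Conditions: NaH, THF, 0 °C; then 22, −20 °C → rt
Reagents that add atoms: none
Why: SN2 alkylation of a soft 1,3-dicarbonyl enolate by the primary triflate; the stabilised enolate is too weak a base to eliminate HBr or HCl.

Step 20
Reactants: 24 keto diester
Product: 25 di-tert-butyl (5S)-5-bromo-4,4-dimethyl-2-oxocyclohexane-1,3-dicarboxylate
Conditions: (CF3)2CHOH, 2,6-di-tert-butylpyridine, rt
Reagents that add atoms: none
Why: solvolytic ionisation of the tertiary chloride with anchimeric help from the vicinal bromine gives a bromonium ion that the β-keto ester enol carbon opens at the tertiary carbon (chair, C5′–C6′ bond), so the bromide keeps its configuration; bromonium generation from bromochlorides and SN1 alkylation of 1,3-dicarbonyl compounds in this solvent are both known.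

Step 21
Reactants: 25 cyclised keto diester
Product: 27 (4S)-4-bromo-3,3-dimethylcyclohexan-1-one, via keto diacid 26 (not isolated)
Conditions: CF3CO2H, CH2Cl2, rt; then PhMe, 80 °C
Reagents that add atoms: none
Why: acidolysis of both tert-butyl esters and thermal loss of two CO2 from the β-keto diacid; no enolate is formed, which avoids 1,3-elimination of the γ-bromide to a cyclopropane.

Step 22
Reactants: 27 bromo ketone
Product: 28 (4S)-4-bromo-3,3-dimethylcyclohexan-1-ol (both C1 epimers)
Conditions: NaBH4, MeOH, 0 °C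
Reagents that add atoms: none
Why: borohydride reduction; the carbinol configuration does not matter because this carbon becomes sp2 in step 25.

Step 23
Reactants: 28 alcohol; 29 1-phenyl-1H-tetrazole-5-thiol
Product: 30 5-{[(4S)-4-bromo-3,3-dimethylcyclohexyl]sulfanyl}-1-phenyl-1H-tetrazole
Conditions: PPh3, DIAD, THF, 0 °C → rt
Reagents that add atoms: none
Why: Mitsunobu thioetherification (SN2 with inversion at the carbinol carbon); the neopentyl secondary bromide is inert to the thiolate.

Step 24
Reactants: 30 sulfide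
Product: 31 5-{[(4S)-4-bromo-3,3-dimethylcyclohexyl]sulfonyl}-1-phenyl-1H-tetrazole
Conditions: (NH4)6Mo7O24·4H2O (cat.), 30 % H2O2, EtOH, 0 °C → rt
Reagents that add atoms: hydrogen peroxide, OO
Why: molybdate-catalysed peroxide oxidation of the sulfide to the sulfone, which does not touch the alkyl bromide.

**Union and end game**

Step 25
Reactants: 19 hydrindane aldehyde; 31 tetrazolyl sulfone
Product: 32 (1S,2R,3aS,4S,7R,7aS)-4-bromo-1-{(E)-[(4S)-4-bromo-3,3-dimethylcyclohexylidene]methyl}-2,7-bis[(tert-butyldimethylsilyl)oxy]-3a,7-dimethyloctahydro-1H-indene (hydrindane C1 on the C2′ side)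
Conditions: KHMDS, DME, −60 °C; then 19, −60 °C → rt; (E)-isomer separated on AgNO3–SiO2
Reagents that add atoms: none
Why: Julia–Kocienski olefination (addition, Smiles rearrangement, loss of SO2 and tetrazolone) joins C8 to C1′ without exposing a ketone enolate to the γ-bromide; because C2′H2 and C6′H2 differ only beyond the allylic position little geometric bias is expected, so the (E)-isomer is isolated by chromatography.

Step 26
Reactants: 32 (E)-alkene
Product: 35 C2,C7-bis(tert-butyldimethylsilyl) ether of the target, via iodo acetate 33 (not isolated), via acetoxonium ion 34 (not isolated)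
Conditions: I2, AgOAc, AcOH, rt, dark; then AcOH–H2O, 60 °C
Reagents that add atoms: silver acetate, CC(=O)[O-].[Ag+]; water, O
Why: Acetyl hypoiodite from I2 and AgOAc adds iodine reversibly to the C8=C1′ alkene, acetate opens the unsymmetrical iodonium ion at the tertiary carbon C1′ anti to iodine (33), the acetate carbonyl displaces the silver-activated iodide at C8 with inversion to give the 2-methyl-1,3-dioxolan-2-ylium ion 34, and water opens 34 to an orthoacid that collapses, and equilibrates in warm acetic acid, to the secondary C8 acetate with the tertiary C1′ hydroxyl free. This is the Woodward cis-hydroxylation (Prévost reaction under wet conditions), the standard way to place two oxygens syn on the alkene face opposite to the one taken by the electrophile. It closes no ring of the product; the dioxolanylium ring is transient. Both new stereocentres follow from the iodonium face: the two oxygens enter together on the other face, so the (E)-geometry of 32 fixes C8 relative to C1′ (8R with 1′R) and the face fixes both relative to the hydrindane. The face should be set by allylic 1,3-strain: C1–H eclipses the alkene toward C2′H2, which puts C7a with the peri equatorial C7 methyl over one face and C2 on the other, so iodine is expected on the C2 side and the oxygens on the C7a side as in the target, while on the cyclohexane the C8 arm stays equatorial and C1′–O becomes axial in the chair with equatorial bromine. The step therefore needs opening of the C2-side iodonium ion only and geometrically pure 32; the silyl ethers at C2 and C7 prevent iodo-etherification and lactol formation.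

Step 27
Reactants: 35 bis-silyl ether
Product: 36 (R)-[(1S,2R,3aS,4S,7R,7aS)-4-bromo-2,7-dihydroxy-3a,7-dimethyloctahydro-1H-inden-1-yl][(1R,4S)-4-bromo-1-hydroxy-3,3-dimethylcyclohexyl]methyl acetate (CNP0166243.1)
Conditions: HF·pyridine, pyridine, THF, 0 °C → rt
Reagents that add atoms: none
Why: fluoride-mediated desilylation under buffered, weakly acidic conditions removes the secondary and, more slowly, the tertiary silyl ether and should leave the C8 acetate in place.

**Compound list**
1 | dimethyl (2-oxopropyl)phosphonate | COP(=O)(OC)CC(C)=O | starting material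
2 | 1-bromo-3-methylbut-2-ene | CC(C)=CCBr | starting material
3 | dimethyl (6-methyl-2-oxohept-5-en-1-yl)phosphonate | COP(=O)(OC)CC(=O)CCC=C(C)C | intermediate
4 | 2-[(tert-butyldimethylsilyl)oxy]acetaldehyde | O=CCO[Si](C)(C)C(C)(C)C | starting material
5 | (2E)-1-[(tert-butyldimethylsilyl)oxy]-8-methylnona-2,7-dien-4-one | CC(C)=CCCC(=O)/C=C/CO[Si](C)(C)C(C)(C)C | intermediate
6 | (2E,7E)-1-[(tert-butyldimethylsilyl)oxy]-9-hydroxy-8-methylnona-2,7-dien-4-one | OC/C(C)=C/CCC(=O)/C=C/CO[Si](C)(C)C(C)(C)C | intermediate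
7 | (2E)-1-[(tert-butyldimethylsilyl)oxy]-6-[(2R,3R)-3-(hydroxymethyl)-3-methyloxiran-2-yl]hex-2-en-4-one | OC[C@@]1(C)O[C@@H]1CCC(=O)/C=C/CO[Si](C)(C)C(C)(C)C | intermediate
8 | (2E,7S,8R)-7-bromo-1-[(tert-butyldimethylsilyl)oxy]-8,9-dihydroxy-8-methylnon-2-en-4-one | OC[C@@](C)(O)[C@@H](Br)CCC(=O)/C=C/CO[Si](C)(C)C(C)(C)C | intermediate
9 | (2E,7S)-7-bromo-1-[(tert-butyldimethylsilyl)oxy]-7-[(2R)-2-methyloxiran-2-yl]hept-2-en-4-one | C[C@@]1(CO1)[C@@H](Br)CCC(=O)/C=C/CO[Si](C)(C)C(C)(C)C | intermediate
10 | (3Z,7S)-7-bromo-1-[(tert-butyldimethylsilyl)oxy]-7-[(2R)-2-methyloxiran-2-yl]-4-[(triethylsilyl)oxy]hept-3-ene | C[C@@]1(CO1)[C@@H](Br)CC/C(O[Si](CC)(CC)CC)=C/CCO[Si](C)(C)C(C)(C)C | intermediate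
11 | (2S,3R,4S)-4-bromo-2-{2-[(tert-butyldimethylsilyl)oxy]ethyl}-3-(hydroxymethyl)-3-methylcyclohexan-1-one (Br, CH2OH and side chain equatorial, methyl axial) | OC[C@]1(C)[C@@H](Br)CCC(=O)[C@H]1CCO[Si](C)(C)C(C)(C)C | intermediate
12 | (1R,2S,3R,4S)-4-bromo-2-{2-[(tert-butyldimethylsilyl)oxy]ethyl}-3-(hydroxymethyl)-1,3-dimethylcyclohexan-1-ol | OC[C@]1(C)[C@@H](Br)CC[C@@](C)(O)[C@H]1CCO[Si](C)(C)C(C)(C)C | intermediate
13 | (1R,2S,3R,6S)-6-bromo-2-{2-[(tert-butyldimethylsilyl)oxy]ethyl}-3-hydroxy-1,3-dimethylcyclohexane-1-carbaldehyde | O=C[C@]1(C)[C@@H](Br)CC[C@@](C)(O)[C@H]1CCO[Si](C)(C)C(C)(C)C | intermediate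
14 | (1R,2S,3R,6S)-6-bromo-3-[(tert-butyldimethylsilyl)oxy]-2-{2-[(tert-butyldimethylsilyl)oxy]ethyl}-1,3-dimethylcyclohexane-1-carbaldehyde | O=C[C@]1(C)[C@@H](Br)CC[C@@](C)(O[Si](C)(C)C(C)(C)C)[C@H]1CCO[Si](C)(C)C(C)(C)C | intermediate
15 | 2-methoxyvinyl homologue of 14 (methyl enol ether at C3a, E/Z mixture; ring configuration as in 14) | COC=C[C@]1(C)[C@@H](Br)CC[C@@](C)(O[Si](C)(C)C(C)(C)C)[C@H]1CCO[Si](C)(C)C(C)(C)C | intermediate
16 | 2-[(1S,2S,3R,6S)-6-bromo-3-[(tert-butyldimethylsilyl)oxy]-2-(2-hydroxyethyl)-1,3-dimethylcyclohexyl]acetaldehyde | O=CC[C@]1(C)[C@@H](Br)CC[C@@](C)(O[Si](C)(C)C(C)(C)C)[C@H]1CCO | intermediate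
17 | 2-[(1S,2S,3R,6S)-6-bromo-3-[(tert-butyldimethylsilyl)oxy]-1,3-dimethyl-2-(2-oxoethyl)cyclohexyl]acetaldehyde | O=CC[C@]1(C)[C@@H](Br)CC[C@@](C)(O[Si](C)(C)C(C)(C)C)[C@H]1CC=O | intermediate
18 | (1S,2R,3aS,4S,7R,7aS)-4-bromo-7-[(tert-butyldimethylsilyl)oxy]-2-hydroxy-3a,7-dimethyloctahydro-1H-indene-1-carbaldehyde | O=C[C@@H]1[C@H](O)C[C@]2(C)[C@@H](Br)CC[C@@](C)(O[Si](C)(C)C(C)(C)C)[C@@H]12 | intermediate
19 | (1S,2R,3aS,4S,7R,7aS)-4-bromo-2,7-bis[(tert-butyldimethylsilyl)oxy]-3a,7-dimethyloctahydro-1H-indene-1-carbaldehyde | O=C[C@@H]1[C@H](O[Si](C)(C)C(C)(C)C)C[C@]2(C)[C@@H](Br)CC[C@@](C)(O[Si](C)(C)C(C)(C)C)[C@@H]12 | intermediate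
20 | 3-methylbut-2-en-1-ol | CC(C)=CCO | starting material
21 | (2S)-2-bromo-3-chloro-3-methylbutan-1-ol | OC[C@H](Br)C(C)(C)Cl | intermediate
22 | (2S)-2-bromo-3-chloro-3-methylbutyl trifluoromethanesulfonate | FC(F)(F)S(=O)(=O)OC[C@H](Br)C(C)(C)Cl | intermediate
23 | di-tert-butyl 3-oxopentanedioate | CC(C)(C)OC(=O)CC(=O)CC(=O)OC(C)(C)C | starting material
24 | di-tert-butyl 2-[(2S)-2-bromo-3-chloro-3-methylbutyl]-3-oxopentanedioate | CC(C)(C)OC(=O)CC(=O)C(C[C@H](Br)C(C)(C)Cl)C(=O)OC(C)(C)C | intermediate
25 | di-tert-butyl (5S)-5-bromo-4,4-dimethyl-2-oxocyclohexane-1,3-dicarboxylate | CC(C)(C)OC(=O)C1C[C@H](Br)C(C)(C)C(C(=O)OC(C)(C)C)C1=O | intermediate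
26 | (5S)-5-bromo-4,4-dimethyl-2-oxocyclohexane-1,3-dicarboxylic acid (keto diacid, not isolated) | OC(=O)C1C[C@H](Br)C(C)(C)C(C(O)=O)C1=O | intermediate
27 | (4S)-4-bromo-3,3-dimethylcyclohexan-1-one | O=C1CC[C@H](Br)C(C)(C)C1 | intermediate
28 | (4S)-4-bromo-3,3-dimethylcyclohexan-1-ol (both C1 epimers) | OC1CC[C@H](Br)C(C)(C)C1 | intermediate
29 | 1-phenyl-1H-tetrazole-5-thiol | SC1=NN=NN1c1ccccc1 | starting material
30 | 5-{[(4S)-4-bromo-3,3-dimethylcyclohexyl]sulfanyl}-1-phenyl-1H-tetrazole | C1(SC2=NN=NN2c2ccccc2)CC[C@H](Br)C(C)(C)C1 | intermediate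
31 | 5-{[(4S)-4-bromo-3,3-dimethylcyclohexyl]sulfonyl}-1-phenyl-1H-tetrazole | O=S(=O)(C1CC[C@H](Br)C(C)(C)C1)C1=NN=NN1c1ccccc1 | intermediate
32 | (1S,2R,3aS,4S,7R,7aS)-4-bromo-1-{(E)-[(4S)-4-bromo-3,3-dimethylcyclohexylidene]methyl}-2,7-bis[(tert-butyldimethylsilyl)oxy]-3a,7-dimethyloctahydro-1H-indene | C1(=C/[C@@H]2[C@H](O[Si](C)(C)C(C)(C)C)C[C@]3(C)[C@@H](Br)CC[C@@](C)(O[Si](C)(C)C(C)(C)C)[C@@H]23)/CC[C@H](Br)C(C)(C)C1 | intermediate
33 | iodo acetate: C8 iodide anti to the C1′ acetate (not isolated) | I[C@@H]([C@@H]1[C@H](O[Si](C)(C)C(C)(C)C)C[C@]2(C)[C@@H](Br)CC[C@@](C)(O[Si](C)(C)C(C)(C)C)[C@@H]12)[C@@]1(OC(C)=O)CC[C@H](Br)C(C)(C)C1 | intermediate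
34 | acetoxonium ion: 2-methyl-1,3-dioxolan-2-ylium ion spanning C8–O and C1′–O (not isolated) | CC1=[O+][C@@]2(CC[C@H](Br)C(C)(C)C2)[C@H](O1)[C@@H]1[C@H](O[Si](C)(C)C(C)(C)C)C[C@]2(C)[C@@H](Br)CC[C@@](C)(O[Si](C)(C)C(C)(C)C)[C@@H]12 | intermediate
35 | C2,C7-bis(tert-butyldimethylsilyl) ether of the target (C8 acetate, C1′ hydroxyl free) | CC(=O)O[C@H]([C@@H]1[C@H](O[Si](C)(C)C(C)(C)C)C[C@]2(C)[C@@H](Br)CC[C@@](C)(O[Si](C)(C)C(C)(C)C)[C@@H]12)[C@@]1(O)CC[C@H](Br)C(C)(C)C1 | intermediate
36 | (R)-[(1S,2R,3aS,4S,7R,7aS)-4-bromo-2,7-dihydroxy-3a,7-dimethyloctahydro-1H-inden-1-yl][(1R,4S)-4-bromo-1-hydroxy-3,3-dimethylcyclohexyl]methyl acetate | CC(=O)O[C@H]([C@@H]1[C@H](O)C[C@]2(C)[C@@H](Br)CC[C@@](C)(O)[C@@H]12)[C@@]1(O)CC[C@H](Br)C(C)(C)C1 | target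

**Step count**
Total: 27 steps. Longest linear sequence: 19 steps (steps 1–16, then 25–27).

**Steps most likely to fail**

1. Step 8 (proposed new method). What may go wrong: the epoxide opens without bromine participation (inversion at C3a), a hydride shift gives an aldehyde, or the enol ether is protodesilylated before the C–C bond forms. Fallback, by known chemistry, from 9 back to 11: HCl in Et2O at −40 °C opens the oxirane at the tertiary carbon (bromine-assisted, retention) to chlorohydrin F1. TESCl/imidazole gives triethylsilyl ether F2, and hydrosilylation as in step 7 gives silyl enol ether F3. Solvolysis of F3 in (CF3)2CHOH with a hindered pyridine, the established way to turn a secondary-bromide/tertiary-chloride pair into a configurationally defined bromonium ion that a π-nucleophile captures, should give cyclohexanone F4. PPTS in MeOH removes the primary triethylsilyl group and returns to 11.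

2. Step 26. What may go wrong: poor facial selectivity, with iodine adding on the C7a side and both new centres coming out inverted, or slow iodonium opening next to the C2 silyl ether. Fallback from 32 back to 35: OsO4 (cat.)/NMO dihydroxylation places both oxygens on the face the electrophile takes, the opposite of the Woodward outcome, so it should give diol F5 if the C7a side is the accessible one. Ac2O/pyridine/DMAP then acetylates only the secondary C8 hydroxyl and returns to 35.

3. Step 25. What may go wrong: poor geometric selectivity with incomplete chromatographic resolution, or sluggish addition of the hindered secondary sulfonyl anion with β-elimination of the silyloxy group of 19. Fallback from 19 (with ketone 27) back to 32, a stepwise Horner–Wittig olefination: NaBH4 gives alcohol F6; I2/PPh3/imidazole gives iodide F7; Michaelis–Arbuzov reaction with Ph2POEt at 120 °C gives phosphine oxide F8. Lithiation (n-BuLi, THF, −78 °C) and addition to 27 gives separable diastereomeric adducts, from which β-hydroxy phosphine oxide F9 (like configuration at C8/C1′) is isolated. Its stereospecific syn-elimination with NaH in DMF gives geometrically pure 32.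

Further compounds
F1 | step 8 | (2E,7S,8R)-7-bromo-1-[(tert-butyldimethylsilyl)oxy]-8-chloro-9-hydroxy-8-methylnon-2-en-4-one | OC[C@@](C)(Cl)[C@@H](Br)CCC(=O)/C=C/CO[Si](C)(C)C(C)(C)C
F2 | step 8 | 9-O-triethylsilyl ether of F1 | CC[Si](CC)(CC)OC[C@@](C)(Cl)[C@@H](Br)CCC(=O)/C=C/CO[Si](C)(C)C(C)(C)C
F3 | step 8 | (Z)-triethylsilyl enol ether of F2 (C7=C7a) | CC[Si](CC)(CC)OC[C@@](C)(Cl)[C@@H](Br)CC/C(O[Si](CC)(CC)CC)=C/CCO[Si](C)(C)C(C)(C)C
F4 | step 8 | O-triethylsilyl ether of 11 | CC[Si](CC)(CC)OC[C@]1(C)[C@@H](Br)CCC(=O)[C@H]1CCO[Si](C)(C)C(C)(C)C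
F5 | step 26 | C8,C1′-diol corresponding to 35 (no acetate) | O[C@H]([C@@H]1[C@H](O[Si](C)(C)C(C)(C)C)C[C@]2(C)[C@@H](Br)CC[C@@](C)(O[Si](C)(C)C(C)(C)C)[C@@H]12)[C@@]1(O)CC[C@H](Br)C(C)(C)C1
F6 | step 25 | C8 primary alcohol from 19 | OC[C@@H]1[C@H](O[Si](C)(C)C(C)(C)C)C[C@]2(C)[C@@H](Br)CC[C@@](C)(O[Si](C)(C)C(C)(C)C)[C@@H]12
F7 | step 25 | C8 iodide | IC[C@@H]1[C@H](O[Si](C)(C)C(C)(C)C)C[C@]2(C)[C@@H](Br)CC[C@@](C)(O[Si](C)(C)C(C)(C)C)[C@@H]12
F8 | step 25 | C8 diphenylphosphine oxide | O=P(c1ccccc1)(c1ccccc1)C[C@@H]1[C@H](O[Si](C)(C)C(C)(C)C)C[C@]2(C)[C@@H](Br)CC[C@@](C)(O[Si](C)(C)C(C)(C)C)[C@@H]12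
F9 | step 25 | β-hydroxy phosphine oxide (P on C8 and OH on C1′ on the same side as the oxygens of 35) | O=P(c1ccccc1)(c1ccccc1)[C@H]([C@@H]1[C@H](O[Si](C)(C)C(C)(C)C)C[C@]2(C)[C@@H](Br)CC[C@@](C)(O[Si](C)(C)C(C)(C)C)[C@@H]12)[C@@]1(O)CC[C@H](Br)C(C)(C)C1
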